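All constants are made up.

5 questions stand on 4 set-ups that differ in when coupling partner and substrate arrive.

    coupling partner + free catalyst → catalyst intermediate A (k1 = 29 M⁻¹ min⁻¹)
    catalyst intermediate A → by-product + catalyst intermediate B (k2 = 26 min⁻¹)
    substrate + catalyst intermediate B → catalyst intermediate C (k3 = 220 M⁻¹ min⁻¹)
    catalyst intermediate C → free catalyst + product (k4 = 28 min⁻¹)
    coupling partner + precatalyst → free catalyst + spent reagent (k5 = 0.31 M⁻¹ min⁻¹)

in all of them: precatalyst 1 mol%

| run | substrate | coupling partner | time | remark |
|---|---|---|---|---|
| alder | 0.10 M | 1.50 equiv (fed, over 2.00 h) | 2.0 h | a stirred flask in which coupling partner is dosed at a steady rate over 2.00 h without added volume, worked up at 2.0 h |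
| oak | 0.10 M | 1.50 equiv |  | one stirred flow tank at steady state, fed with the mixture as stated, mean residence time 2.0 h |
| ash | 0.10 M | 1.50 equiv | 2.0 h | everything together in a closed stirred flask, run for 2.0 h |
| elm | 0.10 M (fed, over 2.00 h) | 1.50 equiv | 2.0 h | a stirred flask in which substrate is dosed at a steady rate over 2.00 h without added volume, worked up at 2.0 h |

- the set-up with the highest amount of product at the outlet or at the end, in percent of the substrate put in ("none" if the first two lie within 2 percentage points) (alder / oak / ash / elm / none)
- amount of product at the outlet or at the end, in percent of the substrate put in, alder
- amount of product at the outlet or at the end, in percent of the substrate put in, oak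
- amount of product at the outlet or at the end, in percent of the substrate put in, ash
- amount of product at the outlet or at the end, in percent of the substrate put in, elm

- the stated concentrations are those of everything mixed, before any reaction; amounts are the same in each set-up
- the feed brings no volume worth counting
- run time (alder): 2.0 h

**Main step.** Each catalyst round takes one coupling partner and gives one product. I freeze the catalyst at its charge, c = 1.00 mM, and reckon alder, dosed at f = 0.0750 M h⁻¹. With c held as free catalyst from the start, step 1 is pseudo-first-order in coupling partner, with time constant τ = 34.5 min. Coupling partner then levels at fτ = 0.0431 M. The 0.107 M turned over exceeds the substrate charge, so this picture gives 100 percent.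

**Adding activation.** Free catalyst comes from precatalyst by step 5, and coupling partner in alder starts at nothing; I take it as rising about as ft, with none taken by step 1. Precatalyst therefore falls as the exponential of minus the square of t/t_a. Here t_a, the activation time, is the time by which coupling partner rising as ft has taken the precatalyst down one e-fold: 71.8 min. Treating the catalyst as switched on at t_a, coupling partner stands at 0.0897 M and relaxes toward fτ over the remaining 48.2 min. That ends at 0.0547 M and gives 95.3%.

**Adding the rest.** With substrate taken at its charge, steps 2 to 4 hold the catalyst for 0.120 min per round, out of 0.800 min per round at the dose rate. So τ lengthens to 40.5 min, and the same sum gives alder 87.4%, the figure I commit to. In ash, coupling partner starts at its charge; taken as held there, it gives a precatalyst time constant of 21.5 min, 3.34 times shorter than t_a. In this reckoning activation plus turnover take about 59.4 min, which is less than the run, so I put ash above alder.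

**The forecast.** It names ash as best, with alder 75%, oak 87%, ash 99.9% and elm 89.5%, holding that “dosing the coupling partner starves both activation and the cycle”. My alder figure stands above its figure.

**The result.** Ash comes out highest: alder 76.2%, oak 86.6%, ash >99.9%, elm 92.2%. Alder lands below my figure: at 2.00 h it still holds 24% of its substrate and 48% of its coupling partner. Put to use at 1.00 h, t_a gives 49.8% of the precatalyst left, and alder reads 52.8%.

**A neighbour.** Alder dosed with 0.900 equiv of coupling partner has a longer activation time, 92.7 min, which in my reckoning leaves 18.7% of the precatalyst at 2.00 h. The computed neighbour holds 29.0% of its precatalyst and gives 42.1% product.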